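At early times the two earlier runs, gamma and eta, can't be told apart: at 1.50 min they hold 15.4% and 14.5% of monomer in chains, within the scatter. They part later.

| flask | free monomer | transfer agent | initiator | impurity | remark | time |
|---|---|---|---|---|---|---|
| gamma | 0.10 M (fed, over 3.0 min) | 0.026 M | 2.1 mM | 0.34 mM | run made earlier |  |
| eta | 0.10 M (fed, over 3.0 min) | 0.038 M | 2.1 mM | 0.34 mM | run made earlier |  |
| teal | 0.10 M (fed, over 3.0 min) | 0.0300 M | 2.1 mM | 0.34 mM |  | 10 min |
| ochre | 0.10 M (fed, over 3.0 min) | 0.0600 M | 2.1 mM | 0.34 mM |  | 10 min |

| run | time / min | monomer in chains / % | free monomer / % |
|---|---|---|---|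
| gamma | 0.833 | 3.8 | 21.5 |
| gamma | 1.50 | 15.4 | 34.5 |
| gamma | 3.00 | 39.9 | 63.1 |
| gamma | 5.00 | 52.4 | 45.6 |
| gamma | 10.0 | 58.1 | 40.0 |
| eta | 0.833 | 4.6 | 23.2 |
| eta | 1.50 | 14.5 | 36.3 |
| eta | 3.00 | 33.0 | 67.3 |
| eta | 5.00 | 41.3 | 56.1 |
| eta | 10.0 | 46.5 | 53.7 |

(readings scatter by 1 percentage point)

- the average divides the monomer in chains by the number of chains begun, living and dead together
- the numbers in the tables scatter with a standard deviation of 1 percentage point
- the earlier runs do not show the number of chains; that part of a forecast is a guess
- percentages count the whole charge, also what has not yet gone in

1. which of the two ends with the longer chains by the average number of monomer units in a chain (chains begun, living or dead) ("neither" if they lie within 10%) (teal / ochre / neither)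
2. average number of monomer units in a chain (chains begun, living or dead) at the end, teal
3. average number of monomer units in a chain (chains begun, living or dead) at the end, ochre

The average length is monomer in chains over chains begun, so two estimates are needed. The count comes first. Each impurity is taken to consume one initiator before that initiator begins a chain, with impurity as the limiting reagent of this loss. That gives 1.76 mM, the chains begun, initiator charge less impurity charge. The runs show no chains, so this count is a guess, and it is the same for teal and ochre.

Next comes the monomer in chains at the end. Gamma ends at 58.1% with 0.026 M of transfer agent, and eta at 46.5% with 0.038 M. A straight line through these two points puts ochre, at 0.0600 M, at 25.2%, a length of 14.3.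

That line is the weak link, since ochre at 0.0600 M lies above both runs. Suppose a chain stops growing at a rate with a fixed term and a term in [transfer agent]. The monomer it takes up then goes roughly as the inverse of that rate, so the reciprocal of the fraction in chains should run about straight in [transfer agent]. Between the two runs that reciprocal has a slope of 35.8 L mol⁻¹ against [transfer agent]. Teal then ends at 53.6% and ochre at 34.0%, both estimates that carry the scatter of the readings. The lengths committed to are 30.5 for teal and 19.3 for ochre, so teal is longer by more than the margin.

The forecast also names teal, with lengths 31 for teal and 12.5 for ochre. Its ground: “so I read transfer as chain-killing without effective restart”. It uses the same count, about 1.76 mM, but takes ochre to about 22% where the reckoning here takes 34.0%.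

The flask gives teal the longer chains, with lengths 30.8 for teal and 18.3 for ochre, so the forecast's ochre length is low by a factor of 1.46.

    living end + free monomer → dead end A (k = 0.0693 L mol⁻¹ s⁻¹)
    initiator + impurity → spent initiator B (k = 402 L mol⁻¹ s⁻¹)
    free monomer + living end → monomer in chains + living end, rate k3*[living end]*[free monomer] (k = 6.36 L mol⁻¹ s⁻¹)
    living end + transfer agent → dead chain (kL = 0.195 L mol⁻¹ s⁻¹)
    free monomer + initiator → living end + monomer in chains (k = 2.69 L mol⁻¹ s⁻¹)

Ochre ends with 32.1% of monomer in chains at 10.0 min, where the forecast took about 22%. Its dead chain, dead end A and living end add up to 1.76 mM, the 1.76 mM reckoned above. In the same flask as ochre with 0.0036 M of initiator, the same subtraction gives 3.26 mM chains begun, and 51.8% of monomer in chains over that count gives 15.9. The computed length there is 15.9.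

(The earlier runs and the new flask were computed with constants of no real substance, noise included.)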